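**Retrosynthetic overview**

1. The target is (5S,6S,7S,10S)-6β,7α-diacetoxylabda-8,13E-dien-15-ol; the C15 alcohol is unmasked last from a silyl ether and both acetates come from a 6β,7α-diol.
2. C9–C11 is cut to a C9 enol triflate and a C11–C16 alkylborane (B-alkyl Suzuki–Miyaura); because C10 is quaternary, a C9 ketone can enolize only toward C8, which fixes the C8=C9 alkene.
3. The C7 and C6 oxygens come from a C6 silyl enol ether by Rubottom oxidation (7α-OH) and hydride reduction (6β-OH), both from the α face, away from the axial C10 and C4β methyl groups.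
4. Enabling feature: ring B (C5–C6–C7–C8–C9–C10) is a six-membered ring that shares the C5–C10 bond with ring A and carries oxygen on the adjacent C6/C7 pair. A retro-[4+2] across C5–C10 and C8–C9 therefore opens both rings at once to an acyclic 2-silyloxydiene (C5=C6(OSi)–C7=C8) linked through C1–C4 (gem-dimethyl C4) to an (E)-nitroalkene (C9=C10), the nitro group being a C9-ketone equivalent.
5. The triene is made in five steps from 5-bromo-2-methylpent-1-ene, mesityl oxide and acetaldehyde; ring A and ring B form together in the cycloaddition.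

Key step: step 6

Remark: bicyclic intermediates are named with drimane/labdane numbering (β = face of the C10 methyl) and the SMILES strings are definitive; the thiourea antipode used is the one that gives the 10S series, and it is assumed that the (E)-nitroalkene 10 is separated from any (Z) isomer before use.

**Route**

Step 1
Reactants: 1 5-bromo-2-methylpent-1-ene; 2 4-methylpent-3-en-2-one (mesityl oxide)
Product: 4 4,4,8-trimethylnon-8-en-2-one, via Grignard reagent 3 (not isolated)
Conditions: Mg, THF, rt; then CuI (10 mol %), 2, THF, −20 to 0 °C; 1 M HCl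
Reagents that add atoms: none
Why: Copper-catalysed conjugate addition of the primary Grignard reagent to the β,β-disubstituted enone builds the quaternary gem-dimethyl carbon (future C4); no stereocenter is formed.

Step 2
Reactants: 4 4,4,8-trimethylnon-8-en-2-one; 5 acetaldehyde
Product: 7 2-hydroxy-6,6,10-trimethylundec-10-en-4-one (racemic), via lithium enolate 6 (not isolated)
Conditions: LiN(iPr)2 (LDA), THF, −78 °C; 5, −78 °C; AcOH quench
Reagents that add atoms: none
Why: Kinetic deprotonation takes place at the methyl group and not at the neopentyl methylene, and the lithium enolate undergoes a crossed aldol addition to acetaldehyde; the carbinol center forms as a racemate and is removed in step 3.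

Step 3
Reactants: 7 2-hydroxy-6,6,10-trimethylundec-10-en-4-one
Product: 9 (2E)-6,6,10-trimethylundeca-2,10-dien-4-one, via mesylate 8 (not isolated)
Conditions: MsCl, Et3N (excess), CH2Cl2, 0 °C to rt
Reagents that add atoms: none
Why: Mesylation followed by E1cB elimination completes the aldol condensation and should give the conjugated enone as the thermodynamically favoured E isomer.

Step 4
Reactants: 9 (2E)-6,6,10-trimethylundeca-2,10-dien-4-one
Product: 10 (2E,10E)-6,6,10-trimethyl-11-nitroundeca-2,10-dien-4-one
Conditions: AgNO2 (3 equiv), TEMPO (0.4 equiv), 4 Å molecular sieves, 1,2-dichloroethane, 70 °C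
Reagents that add atoms: silver nitrite AgNO2, [Ag+].[O-]N=O
Why: Radical nitration of an alkene (nitrogen dioxide adds to the terminal carbon of the electron-rich 1,1-disubstituted alkene and TEMPO removes a hydrogen next to the tertiary radical) should give the conjugated nitroalkene and leave the electron-poor enone alone; the E isomer, with the nitro group cis to the smaller methyl group, is expected to predominate.

Step 5
Reactants: 10 (2E,10E)-6,6,10-trimethyl-11-nitroundeca-2,10-dien-4-one
Product: 11 tert-butyldimethyl{[(2E,4Z,10E)-6,6,10-trimethyl-11-nitroundeca-2,4,10-trien-4-yl]oxy}silane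
Conditions: TBSOTf, Et3N, CH2Cl2, −78 to −40 °C; cold non-aqueous work-up, used at once
Reagents that add atoms: tert-butyldimethylsilyl trifluoromethanesulfonate, CC(C)(C)[Si](C)(C)OS(=O)(=O)C(F)(F)F
Why: Soft enolization of the enone at its alpha-prime methylene gives the cross-conjugated 2-silyloxydiene; the Z enol ether, with C4 trans to the propenyl group, avoids allylic strain and puts C4 on the outside of the diene as the cycloaddition needs.

Step 6
Reactants: 11 tert-butyldimethyl{[(2E,4Z,10E)-6,6,10-trimethyl-11-nitroundeca-2,4,10-trien-4-yl]oxy}silane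
Product: 12 6-(tert-butyldimethylsilyloxy)-9β-nitro-11-nordrim-6-ene (5αH/8β-methyl/10β-methyl; trans-fused)
Conditions: 1,1'-(trans-cyclohexane-1,2-diyl)bis{3-[3,5-bis(trifluoromethyl)phenyl]thiourea} (20 mol %; the antipode that furnishes 12), toluene, 4 Å molecular sieves, −30 °C to rt
Reagents that add atoms: none
Why: Proposed new method: the chiral bis-thiourea binds both nitro oxygens and lowers the LUMO of the nitroalkene, so the 2-silyloxydiene adds in a concerted but strongly asynchronous, normal-demand intramolecular Diels–Alder reaction in which the C5–C10 bond (nucleophilic diene terminus to the nitroalkene β-carbon) runs ahead of the C8–C9 bond. The closest known reaction types are the uncatalysed intramolecular Diels–Alder reaction of (E)-1-nitrodeca-1,7,9-trienes, the cycloaddition of 2-silyloxydienes with nitroalkenes, and chiral thiourea catalysis of enantioselective additions to nitroalkenes; making the nitro-triene cycloaddition enantioselective in this way is the new element. Ring A closes through the C5–C10 bond across the four-carbon C1–C4 tether (fused mode, 6-exo with respect to the dienophile, helped by the Thorpe–Ingold effect of the C4 gem-dimethyl group), and ring B is the cycloaddition ring itself, closed suprafacially by C5–C10 and C8–C9. The trans relation of H-5 and the C10 methyl follows from the endo-nitro, chair-like transition state in which the (E)-nitroalkene has its methyl endo and the tether exo; C8 and C9 follow from the (E)-propenyl and (E)-nitroalkene geometries and are erased in steps 7 and 8; the absolute configuration at C10 (S) is set by the catalyst, which shields one enantiotopic face of the bound nitroalkene. The step needs the carbocyclic [4+2] to win over the hetero-[4+2] of the nitroalkene (hydrogen-bond activation is used in place of Lewis acid activation), enantioface control to win over the uncatalysed background (low temperature), and trans fusion over cis fusion (endo preference of the bound nitro group), while regiochemistry is fixed by the tether and by matched polarity.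

Step 7
Reactants: 12 6-(tert-butyldimethylsilyloxy)-9β-nitro-11-nordrim-6-ene
Product: 14 6-(tert-butyldimethylsilyloxy)-11-nordrim-6-en-9-one, via potassium nitronate 13 (not isolated)
Conditions: KOtBu, THF, −40 °C; then aq. TiCl3, NH4OAc buffer (pH 6), THF/H2O, 0 °C to rt
Reagents that add atoms: water, O
Why: Reductive Nef reaction: trivalent titanium reduces the nitronate to the imine, which hydrolyses at pH 6 to the C9 ketone while the silyl enol ether should survive the buffered medium; the C9 stereocenter is destroyed and C8 may epimerize without consequence.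

Step 8
Reactants: 14 6-(tert-butyldimethylsilyloxy)-11-nordrim-6-en-9-one
Product: 16 6-(tert-butyldimethylsilyloxy)-11-nordrima-6,8-dien-9-yl trifluoromethanesulfonate, via potassium enolate 15 (not isolated)
Conditions: KN(SiMe3)2 (KHMDS), THF, −78 to −40 °C; PhNTf2, −78 to 0 °C
Reagents that add atoms: N-phenylbis(trifluoromethanesulfonimide), O=S(=O)(N(c1ccccc1)S(=O)(=O)C(F)(F)F)C(F)(F)F
Why: Because C10 is quaternary the ketone can enolize only toward C8, so O-triflation of the potassium enolate gives a single tetrasubstituted enol triflate that fixes the future C8=C9 alkene; the C8 stereocenter is erased.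

Step 9
Reactants: 16 6-(tert-butyldimethylsilyloxy)-11-nordrima-6,8-dien-9-yl trifluoromethanesulfonate
Product: 18 7α-hydroxy-6-oxo-11-nordrim-8-en-9-yl trifluoromethanesulfonate, via silyloxy epoxide 17 (not isolated)
Conditions: dimethyldioxirane (acetone solution), CH2Cl2, −78 °C; then 1 M HCl (cat.), THF/H2O, 0 °C
Reagents that add atoms: dimethyldioxirane, CC1(C)OO1
Why: Rubottom oxidation: the dioxirane epoxidizes the electron-rich silyl enol ether (the C8=C9 alkene is deactivated by its triflate) from the α face, opposite the axial C10 and C4β methyl groups, and acid opens the silyloxy epoxide to the 7α-hydroxy 6-ketone, which sets C7.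

Step 10
Reactants: 18 7α-hydroxy-6-oxo-11-nordrim-8-en-9-yl trifluoromethanesulfonate
Product: 19 6β,7α-dihydroxy-11-nordrim-8-en-9-yl trifluoromethanesulfonate
Conditions: NaBH4, MeOH/CH2Cl2, −40 to 0 °C
Reagents that add atoms: none
Why: Hydride reduction of the hindered C6 ketone should occur from the α face, because the β face is blocked by the two syn-axial methyl groups, giving the axial 6β-alcohol trans to the 7α-hydroxyl and so setting C6; the enol triflate is inert to NaBH4.

Step 11
Reactants: 20 (2E)-3-methylpent-2-en-4-yn-1-ol
Product: 21 tert-butyl{[(2E)-3-methylpent-2-en-4-yn-1-yl]oxy}diphenylsilane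
Conditions: TBDPSCl, imidazole, CH2Cl2, 0 °C to rt
Reagents that add atoms: tert-butyl(chloro)diphenylsilane, CC(C)(C)[Si](Cl)(c1ccccc1)c1ccccc1
Why: Standard silylation of a primary allylic alcohol; the tert-butyldiphenylsilyl ether survives hydroboration, basic coupling and acetylation and can be removed last without touching acetates.

Step 12
Reactants: 21 tert-butyl{[(2E)-3-methylpent-2-en-4-yn-1-yl]oxy}diphenylsilane
Product: 22 tert-butyl{[(2E)-3-methylpenta-2,4-dien-1-yl]oxy}diphenylsilane
Conditions: H2 (1 atm), Pd/CaCO3 poisoned with Pb(OAc)2, quinoline, hexane/EtOAc, rt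
Reagents that add atoms: none
Why: Semihydrogenation of the terminal alkyne on poisoned palladium should stop at the 1,3-diene and leave the E trisubstituted alkene unchanged.

Step 13
Reactants: 19 6β,7α-dihydroxy-11-nordrim-8-en-9-yl trifluoromethanesulfonate; 22 tert-butyl{[(2E)-3-methylpenta-2,4-dien-1-yl]oxy}diphenylsilane
Product: 24 15-(tert-butyldiphenylsilyloxy)labda-8,13E-diene-6β,7α-diol, via alkylborane 23 (not isolated)
Conditions: 9-BBN dimer, THF, 0 °C to rt (hydroboration of 22); then 19, PdCl2(dppf) (10 mol %), AsPh3, Cs2CO3, DMF/THF/H2O, rt to 45 °C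
Reagents that add atoms: none
Why: Anti-Markovnikov hydroboration of the monosubstituted vinyl group of the diene, then B-alkyl Suzuki–Miyaura coupling with the enol triflate (zerovalent palladium formed in situ from the divalent precatalyst), a coupling known for 2,6,6-trisubstituted cyclohexenyl triflates, attaches C11–C16 and delivers the tetrasubstituted C8=C9 alkene; no stereocenter is formed and the free diol is tolerated.

Step 14
Reactants: 24 15-(tert-butyldiphenylsilyloxy)labda-8,13E-diene-6β,7α-diol
Product: 25 15-(tert-butyldiphenylsilyloxy)labda-8,13E-diene-6β,7α-diyl diacetate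
Conditions: Ac2O, DMAP, pyridine, rt to 40 °C
Reagents that add atoms: acetic anhydride, CC(=O)OC(C)=O
Why: DMAP-catalysed acylation should acetylate both secondary hydroxyl groups, the hindered axial 6β-OH needing excess anhydride and gentle warming; configurations are unchanged.

Step 15
Reactants: 25 15-(tert-butyldiphenylsilyloxy)labda-8,13E-diene-6β,7α-diyl diacetate
Product: 26 (5S,6S,7S,10S)-6β,7α-diacetoxylabda-8,13E-dien-15-ol
Conditions: HF·pyridine, pyridine, THF, 0 °C to rt
Reagents that add atoms: none
Why: Buffered fluoride cleaves the primary silyl ether by Si–F bond formation without acyl migration, hydrolysis of the two secondary acetates or ionization of the allylic 7α-acetate.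

**Compound list**

1 | 5-bromo-2-methylpent-1-ene | C=C(C)CCCBr | starting material
2 | 4-methylpent-3-en-2-one (mesityl oxide) | CC(=O)C=C(C)C | starting material
3 | (4-methylpent-4-en-1-yl)magnesium bromide | C=C(C)CCC[Mg]Br | intermediate
4 | 4,4,8-trimethylnon-8-en-2-one | CC(=O)CC(C)(C)CCCC(C)=C | intermediate
5 | acetaldehyde | CC=O | starting material
6 | lithium 4,4,8-trimethylnona-1,8-dien-2-olate | [Li+].[O-]C(=C)CC(C)(C)CCCC(C)=C | intermediate
7 | 2-hydroxy-6,6,10-trimethylundec-10-en-4-one (racemic) | CC(O)CC(=O)CC(C)(C)CCCC(C)=C | intermediate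
8 | 6,6,10-trimethyl-4-oxoundec-10-en-2-yl methanesulfonate (racemic) | CC(OS(C)(=O)=O)CC(=O)CC(C)(C)CCCC(C)=C | intermediate
9 | (2E)-6,6,10-trimethylundeca-2,10-dien-4-one | C/C=C/C(=O)CC(C)(C)CCCC(C)=C | intermediate
10 | (2E,10E)-6,6,10-trimethyl-11-nitroundeca-2,10-dien-4-one | C/C=C/C(=O)CC(C)(C)CCC/C(C)=C/[N+](=O)[O-] | intermediate
11 | tert-butyldimethyl{[(2E,4Z,10E)-6,6,10-trimethyl-11-nitroundeca-2,4,10-trien-4-yl]oxy}silane | C/C=C/C(O[Si](C)(C)C(C)(C)C)=C/C(C)(C)CCC/C(C)=C/[N+](=O)[O-] | intermediate
12 | 6-(tert-butyldimethylsilyloxy)-9β-nitro-11-nordrim-6-ene (5αH, 8β-methyl, 10β-methyl) | CC(C)(C)[Si](C)(C)OC1=C[C@H](C)[C@H]([N+](=O)[O-])[C@@]2(C)CCCC(C)(C)[C@H]12 | intermediate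
13 | potassium nitronate of 12 | CC(C)(C)[Si](C)(C)OC1=C[C@H](C)C(=[N+]([O-])[O-])[C@@]2(C)CCCC(C)(C)[C@H]12.[K+] | intermediate
14 | 6-(tert-butyldimethylsilyloxy)-11-nordrim-6-en-9-one (8β-methyl) | CC(C)(C)[Si](C)(C)OC1=C[C@H](C)C(=O)[C@@]2(C)CCCC(C)(C)[C@H]12 | intermediate
15 | potassium 6-(tert-butyldimethylsilyloxy)-11-nordrima-6,8-dien-9-olate | CC(C)(C)[Si](C)(C)OC1=CC(C)=C([O-])[C@@]2(C)CCCC(C)(C)[C@H]12.[K+] | intermediate
16 | 6-(tert-butyldimethylsilyloxy)-11-nordrima-6,8-dien-9-yl trifluoromethanesulfonate | CC(C)(C)[Si](C)(C)OC1=CC(C)=C(OS(=O)(=O)C(F)(F)F)[C@@]2(C)CCCC(C)(C)[C@H]12 | intermediate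
17 | 6β-(tert-butyldimethylsilyloxy)-6α,7α-epoxy-11-nordrim-8-en-9-yl trifluoromethanesulfonate | CC(C)(C)[Si](C)(C)O[C@@]13O[C@H]3C(C)=C(OS(=O)(=O)C(F)(F)F)[C@@]2(C)CCCC(C)(C)[C@H]12 | intermediate
18 | 7α-hydroxy-6-oxo-11-nordrim-8-en-9-yl trifluoromethanesulfonate | O=C1[C@@H](O)C(C)=C(OS(=O)(=O)C(F)(F)F)[C@@]2(C)CCCC(C)(C)[C@H]12 | intermediate
19 | 6β,7α-dihydroxy-11-nordrim-8-en-9-yl trifluoromethanesulfonate | O[C@@H]1[C@@H](O)C(C)=C(OS(=O)(=O)C(F)(F)F)[C@@]2(C)CCCC(C)(C)[C@H]12 | intermediate
20 | (2E)-3-methylpent-2-en-4-yn-1-ol | C#C/C(C)=C/CO | starting material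
21 | tert-butyl{[(2E)-3-methylpent-2-en-4-yn-1-yl]oxy}diphenylsilane | C#C/C(C)=C/CO[Si](c1ccccc1)(c1ccccc1)C(C)(C)C | intermediate
22 | tert-butyl{[(2E)-3-methylpenta-2,4-dien-1-yl]oxy}diphenylsilane | C=C/C(C)=C/CO[Si](c1ccccc1)(c1ccccc1)C(C)(C)C | intermediate
23 | 9-{(3E)-5-[(tert-butyldiphenylsilyl)oxy]-3-methylpent-3-en-1-yl}-9-borabicyclo[3.3.1]nonane | CC(C)(C)[Si](c1ccccc1)(c1ccccc1)OC/C=C(C)/CCB1C2CCCC1CCC2 | intermediate
24 | 15-(tert-butyldiphenylsilyloxy)labda-8,13E-diene-6β,7α-diol | O[C@@H]1[C@@H](O)C(C)=C(CC/C(C)=C/CO[Si](c3ccccc3)(c3ccccc3)C(C)(C)C)[C@@]2(C)CCCC(C)(C)[C@H]12 | intermediate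
25 | 15-(tert-butyldiphenylsilyloxy)labda-8,13E-diene-6β,7α-diyl diacetate | CC(=O)O[C@@H]1[C@@H](OC(C)=O)C(C)=C(CC/C(C)=C/CO[Si](c3ccccc3)(c3ccccc3)C(C)(C)C)[C@@]2(C)CCCC(C)(C)[C@H]12 | intermediate
26 | (5S,6S,7S,10S)-6β,7α-diacetoxylabda-8,13E-dien-15-ol | CC(=O)O[C@@H]1[C@@H](OC(C)=O)C(C)=C(CC/C(C)=C/CO)[C@@]2(C)CCCC(C)(C)[C@H]12 | target

**Step count**

Total step count: 15. Longest linear sequence: 13 steps (steps 1 to 10, then 13 to 15).

**Steps most likely to fail**

Step 6 (Proposed new method). The uncatalysed background cycloaddition may compete with the hydrogen-bond-catalysed pathway, so that enantioface discrimination is lost, and the endo preference may be too weak to secure the trans ring fusion. The fallback sets out from 10 and comes back at 12, and uses established primary-amine catalysis of the formal [4+2] of enones with nitroalkenes. A cinchona-derived primary amine (9-amino-9-deoxy-epi-quinine or 9-amino-9-deoxy-epi-quinidine, whichever gives the 10S series, with 2-fluorobenzoic acid, toluene, 40 °C) condenses with the C6 ketone of 10 to a cross-conjugated dienamine. This adds through C5 to the nitroalkene (ring A) and then, as the iminium ion, accepts the nitronate at C8 (ring B). Hydrolysis should give 9β-nitro-11-nordriman-6-one F1 with the same relative configuration, and C5, now next to a ketone, can equilibrate to the trans fusion. Kinetic O-silylation of F1 toward C7 (TBSOTf, Et3N, CH2Cl2, −78 °C; C5 is tertiary and shielded) returns to 12. This replaces hydrogen-bond activation of a preformed silyloxydiene by covalent, stepwise double-Michael catalysis.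

Step 4. Hydrogen abstraction may be unselective, giving deconjugated allylic nitro isomers or E/Z mixtures in place of the conjugated (E)-nitroalkene. The fallback sets out from 9 and comes back at 10 by addition and elimination in two stages. Nitryl iodide, generated from I2 and AgNO2 (Et2O, rt), adds across the 1,1-disubstituted alkene to give (2E)-10-iodo-6,6,10-trimethyl-11-nitroundec-2-en-4-one F2. Et3N (CH2Cl2, 0 °C) then removes HI through the acidic hydrogen alpha to the nitro group, which can only lead to the conjugated nitroalkene 10; the amine also equilibrates it toward the E isomer.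

Step 13. Transmetalation at the tetrasubstituted triflate, flanked by the quaternary C10 and the C8 methyl, may be slow, so that protodeboronation, β-hydride elimination or triflate hydrolysis take over. The fallback sets out from 19 and 23 and comes back at 25 with an iron-catalysed alkyl–alkenyl coupling in place of the palladium/boron coupling. Compound 19 is acetylated first (Ac2O, DMAP, pyridine) to 6β,7α-diacetoxy-11-nordrim-8-en-9-yl trifluoromethanesulfonate F3. Borane 23 is iodinated (I2, NaOMe, THF, 0 °C) to tert-butyl{[(2E)-5-iodo-3-methylpent-2-en-1-yl]oxy}diphenylsilane F4, which with Mg (THF) gives {(3E)-5-[(tert-butyldiphenylsilyl)oxy]-3-methylpent-3-en-1-yl}magnesium iodide F5. Coupling of F5 with F3 under Fe(acac)3 catalysis (THF/NMP, −30 °C), which is expected to outrun addition to the hindered acetates, should give 25 directly.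

**Further compounds**

F1 | step 6 | 9β-nitro-11-nordriman-6-one (5αH, 8β-methyl, 10β-methyl) | O=C1C[C@H](C)[C@H]([N+](=O)[O-])[C@@]2(C)CCCC(C)(C)[C@H]12
F2 | step 4 | (2E)-10-iodo-6,6,10-trimethyl-11-nitroundec-2-en-4-one (racemic) | C/C=C/C(=O)CC(C)(C)CCCC(C)(I)C[N+](=O)[O-]
F3 | step 13 | 6β,7α-diacetoxy-11-nordrim-8-en-9-yl trifluoromethanesulfonate | CC(=O)O[C@@H]1[C@@H](OC(C)=O)C(C)=C(OS(=O)(=O)C(F)(F)F)[C@@]2(C)CCCC(C)(C)[C@H]12
F4 | step 13 | tert-butyl{[(2E)-5-iodo-3-methylpent-2-en-1-yl]oxy}diphenylsilane | CC(C)(C)[Si](c1ccccc1)(c1ccccc1)OC/C=C(C)/CCI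
F5 | step 13 | {(3E)-5-[(tert-butyldiphenylsilyl)oxy]-3-methylpent-3-en-1-yl}magnesium iodide | CC(C)(C)[Si](c1ccccc1)(c1ccccc1)OC/C=C(C)/CC[Mg]I
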